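**Plan**

- Retrosynthesis: with four benzyl ethers added back and C4=O taken down to a carbinol, ring C of the flavanone is opened at the aryl–oxygen bond O1–C8a. This works because O1 is both the oxygen on the C2 stereocentre and the phenolic oxygen of ring A at C8a, so the ring can be closed there while all four bonds at C2 stay as they are.
- The resulting anti-1,3-diol with an ortho bromide on ring A is cut at C2–C3 (Claisen condensation, then two carbonyl reductions), the ring A methyl ketone at C4–C4a (Friedel–Crafts), and the diaryl ether between kaempferol O3 and C4' of ring B (SNAr on methyl 4-fluorobenzoate).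
- Forward: a 2-benzyloxy-6-bromo-4-methoxyacetophenone and a tri-O-benzylkaempferol 3-O-aryl ester are made separately, joined to a 1,3-diketone and reduced in two stages to the diol. Ring C, the only ring formed, is then closed by copper-catalysed intramolecular O-arylation; oxidation at C4 and hydrogenolysis finish the synthesis.
- Stereochemistry: the single stereocentre (C2, S) comes from asymmetric transfer hydrogenation of the ring B carbonyl with an (S,S)-TsDPEN ruthenium catalyst and passes through the ring closure with retention; the C4 carbinol centre is temporary.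

Key step: step 12

Remark on names: rings A, B and C and the locants C2, C3, C4, C4a, C8a refer to the flavanone half. "Kaempferol-3-yl" is the 3,4',5,7-tetraoxygenated 2-aryl-4H-chromen-4-one unit bonded through O3. In the open-chain compounds C1 is the carbon on ring A (later C4) and C3 the carbon on ring B (later C2).

Remark (assumption): diketone 15 is drawn as the diketo tautomer; it should exist mainly as the chelated enol, which equilibrates with the keto form that is reduced in step 10.

**Route**

Step 1
Reactants: 1 1-bromo-3,5-dimethoxybenzene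
Product: 2 1-(2-bromo-4,6-dimethoxyphenyl)ethan-1-one
Conditions: AcCl, AlCl3, CH2Cl2, 0 °C to rt
Reagents that add atoms: acetyl chloride, CC(=O)Cl
Why: Friedel–Crafts acylation should take place at the position para to one methoxy group and ortho to the other (next to bromine) rather than at the more crowded position between the two methoxy groups, the preference this arene also shows in formylation, and the acetyl group deactivates the ring against a second acylation.

Step 2
Reactants: 2 1-(2-bromo-4,6-dimethoxyphenyl)ethan-1-one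
Product: 4 1-(2-bromo-6-hydroxy-4-methoxyphenyl)ethan-1-one, via dichloroboron phenolate 3 (not isolated)
Conditions: BCl3, CH2Cl2, −78 to 0 °C; then H2O
Reagents that add atoms: none
Why: Chelation-directed Lewis-acid ether cleavage: BCl3 bound to the ketone oxygen reaches only the ortho methoxy group, whose methyl leaves as chloromethane, so the para methoxy group and the aryl bromide are untouched and hydrolytic work-up releases the hydrogen-bonded phenol.

Step 3
Reactants: 4 1-(2-bromo-6-hydroxy-4-methoxyphenyl)ethan-1-one
Product: 5 1-[2-(benzyloxy)-6-bromo-4-methoxyphenyl]ethan-1-one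
Conditions: BnBr, K2CO3, DMF, 60 °C
Reagents that add atoms: benzyl bromide, BrCc1ccccc1
Why: Williamson ether synthesis, run warm because the phenol is hydrogen-bonded to the acetyl group; the benzyl ether lets this oxygen be unmasked together with the others in the last step.

Step 4
Reactants: 6 kaempferol
Product: 7 3,4',5,7-tetra-O-acetylkaempferol
Conditions: Ac2O, pyridine, DMAP (cat.), rt
Reagents that add atoms: acetic anhydride, CC(=O)OC(C)=O
Why: Exhaustive O-acetylation with nucleophilic catalysis acylates all four hydroxyls, the chelated 5-OH included, and prepares the differentiation of O7 and O4' from O3 and O5.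

Step 5
Reactants: 7 3,4',5,7-tetra-O-acetylkaempferol
Product: 9 3,5-di-O-acetyl-4',7-di-O-benzylkaempferol, via 7-O-benzyl triacetate 8 (not isolated)
Conditions: BnBr (2.3 equiv), K2CO3, acetone, reflux
Reagents that add atoms: benzyl bromide, BrCc1ccccc1
Why: Benzylative deacetylation, a known way to differentiate flavonol acetates: carbonate cleaves the aryl acetates in the order of acidity of the parent phenols (O7 first, then O4'), each phenoxide is trapped at once by benzyl bromide in a Williamson reaction, and the enol acetate at C3 and the peri-hindered 5-acetate should remain when the bromide is limited to just over two equivalents.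

Step 6
Reactants: 9 3,5-di-O-acetyl-4',7-di-O-benzylkaempferol
Product: 10 4',7-di-O-benzylkaempferol
Conditions: NH3 (7 M in MeOH), THF, rt, argon
Reagents that add atoms: none
Why: Ammonolysis of the two remaining activated (aryl and enol) acetates frees the 3- and 5-hydroxyls without touching the benzyl ethers, and argon protects the electron-rich flavonolate from autoxidation.

Step 7
Reactants: 10 4',7-di-O-benzylkaempferol; 11 methyl 4-fluorobenzoate
Product: 12 methyl 4-[(4',7-di-O-benzylkaempferol-3-yl)oxy]benzoate
Conditions: Cs2CO3, dry DMSO, 100 °C, argon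
Reagents that add atoms: none
Why: Nucleophilic aromatic substitution through a Meisenheimer adduct stabilised by the para ester, carried out by the 3-oxide, the more acidic and more accessible of the two free hydroxyls, while the 5-OH stays locked in its hydrogen bond to the C4 carbonyl and the fluoroarene is used in only slight excess.

Step 8
Reactants: 12 methyl 4-[(4',7-di-O-benzylkaempferol-3-yl)oxy]benzoate
Product: 13 methyl 4-[(4',5,7-tri-O-benzylkaempferol-3-yl)oxy]benzoate
Conditions: BnBr, K2CO3, DMF, 70 °C
Reagents that add atoms: benzyl bromide, BrCc1ccccc1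
Why: Williamson etherification of the chelated 5-OH needs heat but is routine for 5-hydroxyflavones, and it removes the last acidic, copper-binding phenol before the enolate chemistry, the copper step and the periodinane oxidation.

Step 9
Reactants: 5 1-[2-(benzyloxy)-6-bromo-4-methoxyphenyl]ethan-1-one; 13 methyl 4-[(4',5,7-tri-O-benzylkaempferol-3-yl)oxy]benzoate
Product: 15 1-[2-(benzyloxy)-6-bromo-4-methoxyphenyl]-3-{4-[(4',5,7-tri-O-benzylkaempferol-3-yl)oxy]phenyl}propane-1,3-dione, via lithium enolate 14 (not isolated)
Conditions: 5, LiN(SiMe3)2 (2.5 equiv), THF, −78 °C; then 13, −78 °C to rt; aq. NH4Cl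
Reagents that add atoms: none
Why: Crossed Claisen condensation: the lithium enolate of the methyl ketone is acylated by the non-enolisable aryl ester, deprotonation of the 1,3-diketone by the second equivalent of amide base drives the reaction, and the doubly ortho-substituted carbonyl of 5 is too hindered for self-condensation.

Step 10
Reactants: 15 1-[2-(benzyloxy)-6-bromo-4-methoxyphenyl]-3-{4-[(4',5,7-tri-O-benzylkaempferol-3-yl)oxy]phenyl}propane-1,3-dione
Product: 16 (3S)-1-[2-(benzyloxy)-6-bromo-4-methoxyphenyl]-3-hydroxy-3-{4-[(4',5,7-tri-O-benzylkaempferol-3-yl)oxy]phenyl}propan-1-one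
Conditions: RuCl[(S,S)-TsDPEN](p-cymene) (2 mol%), HCO2H/Et3N (5:2), CH2Cl2, 30 °C
Reagents that add atoms: none
Why: Noyori asymmetric transfer hydrogenation: the ruthenium hydride of the (S,S)-ligand delivers hydride through the outer-sphere six-membered transition state to the Re face of the planar carbonyl on ring B (the sense known for acetophenone and for 1,3-diaryl-1,3-diketones), setting C3 as S, whereas the carbonyl on the di-ortho-substituted ring A is twisted and shielded, so reduction should stop at the monoalcohol.

Step 11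
Reactants: 16 (3S)-1-[2-(benzyloxy)-6-bromo-4-methoxyphenyl]-3-hydroxy-3-{4-[(4',5,7-tri-O-benzylkaempferol-3-yl)oxy]phenyl}propan-1-one
Product: 17 (1S,3S)-1-[2-(benzyloxy)-6-bromo-4-methoxyphenyl]-3-{4-[(4',5,7-tri-O-benzylkaempferol-3-yl)oxy]phenyl}propane-1,3-diol
Conditions: Me4NBH(OAc)3, MeCN/AcOH (1:1), −30 °C
Reagents that add atoms: none
Why: Evans–Saksena reduction: the C3 hydroxyl exchanges onto boron and hydride is delivered intramolecularly through a chair-like six-membered transition state, which should give the 1,3-anti diol (1S); this centre is removed again in step 13, so its purity is a convenience and not a requirement.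

Step 12
Reactants: 17 (1S,3S)-1-[2-(benzyloxy)-6-bromo-4-methoxyphenyl]-3-{4-[(4',5,7-tri-O-benzylkaempferol-3-yl)oxy]phenyl}propane-1,3-diol
Product: 18 (2S,4S)-5-(benzyloxy)-7-methoxy-2-{4-[(4',5,7-tri-O-benzylkaempferol-3-yl)oxy]phenyl}chroman-4-ol (2,4-cis flavan-4-ol)
Conditions: CuI (20 mol%), 3,4,7,8-tetramethyl-1,10-phenanthroline (40 mol%), Cs2CO3, toluene, 110 °C, argon
Reagents that add atoms: none
Why: Ullmann-type intramolecular O-arylation: the cesium alkoxide of the C3 hydroxyl binds the phenanthroline-ligated monovalent copper, the ortho C–Br bond adds oxidatively to give an aryl(alkoxo) trivalent copper species held in a seven-membered chelate, and reductive elimination forms O1–C8a. The closest known reaction type is the copper-catalysed cyclisation of 3-(2-bromoaryl)propan-1-ols, secondary benzylic ones included, to chromans and 2-arylchromans. Ring C closes in a six-membered exo mode, the tethered oxygen replacing bromine at the ipso carbon of ring A. No new stereocentre is formed; C2 (from C3 of 17) and C4 (from C1) are carried over with retention because neither carbinol C–O bond is broken. The selectivity needed is between the two hydroxyls and against intermolecular coupling: the C1 hydroxyl could only close a four-membered ring and may instead act as an internal ligand that holds copper next to the C–Br bond, while moderate dilution and the absence of any free phenol (all four are benzyl ethers) should suppress oligomeric ethers. Keeping C4 at the carbinol level removes the retro-aldol and β-elimination pathways that a β-hydroxy ketone would have under carbonate at this temperature.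

Step 13
Reactants: 18 (2S,4S)-5-(benzyloxy)-7-methoxy-2-{4-[(4',5,7-tri-O-benzylkaempferol-3-yl)oxy]phenyl}chroman-4-ol
Product: 19 (2S)-5-(benzyloxy)-7-methoxy-2-{4-[(4',5,7-tri-O-benzylkaempferol-3-yl)oxy]phenyl}chroman-4-one
Conditions: Dess–Martin periodinane, pyridine, CH2Cl2, 0 °C to rt
Reagents that add atoms: none
Why: Dess–Martin oxidation of the secondary benzylic carbinol under pyridine-buffered, non-basic conditions, which should leave C2 untouched because ring opening to the chalcone (retro-oxa-Michael) needs base.

Step 14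
Reactants: 19 (2S)-5-(benzyloxy)-7-methoxy-2-{4-[(4',5,7-tri-O-benzylkaempferol-3-yl)oxy]phenyl}chroman-4-one
Product: 20 (2S)-5-hydroxy-7-methoxy-2-{4-[(kaempferol-3-yl)oxy]phenyl}chroman-4-one (CNP0173006.1)
Conditions: H2 (1 atm), 10% Pd/C, THF/MeOH (1:1), rt
Reagents that add atoms: none
Why: Catalytic hydrogenolysis of the four aryl benzyl ethers, which cleave far faster than the cyclic C2–O1 benzylic ether, the aryl ketone or the flavonol double bond, so stopping the reaction once the benzyl ethers are consumed should give the tetraphenol with C2 intact.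

**Compound list**

1 | 1-bromo-3,5-dimethoxybenzene | COc1cc(Br)cc(OC)c1 | starting material
2 | 1-(2-bromo-4,6-dimethoxyphenyl)ethan-1-one | CC(=O)c1c(Br)cc(OC)cc1OC | intermediate
3 | (2-acetyl-3-bromo-5-methoxyphenoxy)dichloroborane, chelated to the acetyl oxygen (formed in the flask, not isolated) | CC(=O)c1c(Br)cc(OC)cc1OB(Cl)Cl | intermediate
4 | 1-(2-bromo-6-hydroxy-4-methoxyphenyl)ethan-1-one | CC(=O)c1c(Br)cc(OC)cc1O | intermediate
5 | 1-[2-(benzyloxy)-6-bromo-4-methoxyphenyl]ethan-1-one | CC(=O)c1c(Br)cc(OC)cc1OCc1ccccc1 | intermediate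
6 | kaempferol (3,4',5,7-tetrahydroxyflavone) | O=c1c(O)c(-c2ccc(O)cc2)oc2cc(O)cc(O)c12 | starting material
7 | 3,4',5,7-tetra-O-acetylkaempferol | CC(=O)Oc1c(-c2ccc(OC(C)=O)cc2)oc2cc(OC(C)=O)cc(OC(C)=O)c2c1=O | intermediate
8 | 3,4',5-tri-O-acetyl-7-O-benzylkaempferol (formed in the flask, not isolated) | CC(=O)Oc1c(-c2ccc(OC(C)=O)cc2)oc2cc(OCc3ccccc3)cc(OC(C)=O)c2c1=O | intermediate
9 | 3,5-di-O-acetyl-4',7-di-O-benzylkaempferol | CC(=O)Oc1c(-c2ccc(OCc3ccccc3)cc2)oc2cc(OCc3ccccc3)cc(OC(C)=O)c2c1=O | intermediate
10 | 4',7-di-O-benzylkaempferol | Oc1c(-c2ccc(OCc3ccccc3)cc2)oc2cc(OCc3ccccc3)cc(O)c2c1=O | intermediate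
11 | methyl 4-fluorobenzoate | COC(=O)c1ccc(F)cc1 | starting material
12 | methyl 4-[(4',7-di-O-benzylkaempferol-3-yl)oxy]benzoate (5-OH free) | COC(=O)c1ccc(Oc2c(-c3ccc(OCc4ccccc4)cc3)oc3cc(OCc4ccccc4)cc(O)c3c2=O)cc1 | intermediate
13 | methyl 4-[(4',5,7-tri-O-benzylkaempferol-3-yl)oxy]benzoate | COC(=O)c1ccc(Oc2c(-c3ccc(OCc4ccccc4)cc3)oc3cc(OCc4ccccc4)cc(OCc4ccccc4)c3c2=O)cc1 | intermediate
14 | lithium 1-[2-(benzyloxy)-6-bromo-4-methoxyphenyl]ethen-1-olate, the lithium enolate of 5 (formed in the flask, not isolated) | [Li]OC(=C)c1c(Br)cc(OC)cc1OCc1ccccc1 | intermediate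
15 | 1-[2-(benzyloxy)-6-bromo-4-methoxyphenyl]-3-{4-[(4',5,7-tri-O-benzylkaempferol-3-yl)oxy]phenyl}propane-1,3-dione | COc1cc(Br)c(C(=O)CC(=O)c2ccc(Oc3c(-c4ccc(OCc5ccccc5)cc4)oc4cc(OCc5ccccc5)cc(OCc5ccccc5)c4c3=O)cc2)c(OCc2ccccc2)c1 | intermediate
16 | (3S)-1-[2-(benzyloxy)-6-bromo-4-methoxyphenyl]-3-hydroxy-3-{4-[(4',5,7-tri-O-benzylkaempferol-3-yl)oxy]phenyl}propan-1-one | COc1cc(Br)c(C(=O)C[C@H](O)c2ccc(Oc3c(-c4ccc(OCc5ccccc5)cc4)oc4cc(OCc5ccccc5)cc(OCc5ccccc5)c4c3=O)cc2)c(OCc2ccccc2)c1 | intermediate
17 | (1S,3S)-1-[2-(benzyloxy)-6-bromo-4-methoxyphenyl]-3-{4-[(4',5,7-tri-O-benzylkaempferol-3-yl)oxy]phenyl}propane-1,3-diol (anti) | COc1cc(Br)c([C@@H](O)C[C@H](O)c2ccc(Oc3c(-c4ccc(OCc5ccccc5)cc4)oc4cc(OCc5ccccc5)cc(OCc5ccccc5)c4c3=O)cc2)c(OCc2ccccc2)c1 | intermediate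
18 | (2S,4S)-5-(benzyloxy)-7-methoxy-2-{4-[(4',5,7-tri-O-benzylkaempferol-3-yl)oxy]phenyl}chroman-4-ol (2,4-cis) | COc1cc(OCc2ccccc2)c2c(c1)O[C@H](c1ccc(Oc3c(-c4ccc(OCc5ccccc5)cc4)oc4cc(OCc5ccccc5)cc(OCc5ccccc5)c4c3=O)cc1)C[C@@H]2O | intermediate
19 | (2S)-5-(benzyloxy)-7-methoxy-2-{4-[(4',5,7-tri-O-benzylkaempferol-3-yl)oxy]phenyl}chroman-4-one | COc1cc(OCc2ccccc2)c2c(c1)O[C@H](c1ccc(Oc3c(-c4ccc(OCc5ccccc5)cc4)oc4cc(OCc5ccccc5)cc(OCc5ccccc5)c4c3=O)cc1)CC2=O | intermediate
20 | (2S)-5-hydroxy-7-methoxy-2-{4-[(kaempferol-3-yl)oxy]phenyl}chroman-4-one (CNP0173006.1) | COc1cc(O)c2c(c1)O[C@H](c1ccc(Oc3c(-c4ccc(O)cc4)oc4cc(O)cc(O)c4c3=O)cc1)CC2=O | target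

**Step count and risks**

Total step count: 14.
Longest linear sequence: 11 steps (kaempferol 6 to target 20, steps 4 to 14); the ring A branch (steps 1 to 3) joins at step 9.

Steps most likely to fail:

1. Step 12 (ring closure). Oxidative addition of the electron-rich aryl bromide to copper may be slow, so that protodebromination wins. A copper alkoxide may also lose a β-hydride, oxidising one of the benzylic carbinols and opening a retro-aldol cleavage of the chain. The fallback sets out from 17 and comes back at 18 with the same bond made on palladium instead of copper: Pd(OAc)2 with 2-(di-tert-butylphosphino)-1,1'-binaphthyl, Cs2CO3, toluene, 80 °C. Zerovalent palladium inserts readily into the C–Br bond, and the bulky phosphine accelerates C–O reductive elimination from the arylpalladium alkoxide ahead of β-hydride elimination. Secondary alcohols are known to cyclise in this Buchwald–Hartwig etherification manifold with retention. It passes through no compound outside the route (entry F0).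

2. Step 7 (diaryl ether). The ester activates the fluoroarene only moderately, so substitution may be slow. At the temperature then needed, cleavage of the methyl ester by adventitious hydroxide and decomposition of the flavonolate compete. The fallback sets out from 10 and uses the more strongly activated 4-fluorobenzaldehyde (K2CO3, DMF, 80 °C) to give 4-[(4',7-di-O-benzylkaempferol-3-yl)oxy]benzaldehyde F1. Benzylation of the 5-OH (BnBr, K2CO3, DMF, 70 °C) gives 4-[(4',5,7-tri-O-benzylkaempferol-3-yl)oxy]benzaldehyde F2. Aldol addition of lithium enolate 14 (from 5 with LiN(iPr)2, THF, −78 °C) gives racemic 1-[2-(benzyloxy)-6-bromo-4-methoxyphenyl]-3-hydroxy-3-{4-[(4',5,7-tri-O-benzylkaempferol-3-yl)oxy]phenyl}propan-1-one F3. Oxidation of this β-hydroxy ketone with IBX (EtOAc, 75 °C) returns to the route at diketone 15, bypassing steps 8 and 9.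

3. Step 11 (second reduction). The triacetoxyborohydride is a weak hydride donor and the carbonyl is flanked by two ortho substituents, so the reduction may stall. In acetic acid the newly formed, electron-rich benzylic carbinol may ionise and eliminate. The fallback sets out from 16 and reduces under non-acidic Narasaka–Prasad conditions (Et2BOMe, NaBH4, THF/MeOH, −78 °C), where external hydride attacks the boron chelate. This gives the syn diol (1R,3S)-1-[2-(benzyloxy)-6-bromo-4-methoxyphenyl]-3-{4-[(4',5,7-tri-O-benzylkaempferol-3-yl)oxy]phenyl}propane-1,3-diol F4. Because only C3 matters, F4 is closed under the conditions of step 12 to (2S,4R)-5-(benzyloxy)-7-methoxy-2-{4-[(4',5,7-tri-O-benzylkaempferol-3-yl)oxy]phenyl}chroman-4-ol F5. Dess–Martin oxidation erases C4 and returns to the route at 19.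

**Further compounds**

F0 | step 12 | none | none
F1 | step 7 | 4-[(4',7-di-O-benzylkaempferol-3-yl)oxy]benzaldehyde | O=Cc1ccc(Oc2c(-c3ccc(OCc4ccccc4)cc3)oc3cc(OCc4ccccc4)cc(O)c3c2=O)cc1
F2 | step 7 | 4-[(4',5,7-tri-O-benzylkaempferol-3-yl)oxy]benzaldehyde | O=Cc1ccc(Oc2c(-c3ccc(OCc4ccccc4)cc3)oc3cc(OCc4ccccc4)cc(OCc4ccccc4)c3c2=O)cc1
F3 | step 7 | racemic 1-[2-(benzyloxy)-6-bromo-4-methoxyphenyl]-3-hydroxy-3-{4-[(4',5,7-tri-O-benzylkaempferol-3-yl)oxy]phenyl}propan-1-one | COc1cc(Br)c(C(=O)CC(O)c2ccc(Oc3c(-c4ccc(OCc5ccccc5)cc4)oc4cc(OCc5ccccc5)cc(OCc5ccccc5)c4c3=O)cc2)c(OCc2ccccc2)c1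
F4 | step 11 | (1R,3S)-1-[2-(benzyloxy)-6-bromo-4-methoxyphenyl]-3-{4-[(4',5,7-tri-O-benzylkaempferol-3-yl)oxy]phenyl}propane-1,3-diol (syn) | COc1cc(Br)c([C@H](O)C[C@H](O)c2ccc(Oc3c(-c4ccc(OCc5ccccc5)cc4)oc4cc(OCc5ccccc5)cc(OCc5ccccc5)c4c3=O)cc2)c(OCc2ccccc2)c1
F5 | step 11 | (2S,4R)-5-(benzyloxy)-7-methoxy-2-{4-[(4',5,7-tri-O-benzylkaempferol-3-yl)oxy]phenyl}chroman-4-ol (2,4-trans) | COc1cc(OCc2ccccc2)c2c(c1)O[C@H](c1ccc(Oc3c(-c4ccc(OCc5ccccc5)cc4)oc4cc(OCc5ccccc5)cc(OCc5ccccc5)c4c3=O)cc1)C[C@H]2O
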